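A direct plan would make each ring on its own by Michael–Dieckmann annulation of a β-keto ester with methyl crotonate and bromination–dehydrobromination, and join the rings at the end.
Ring A would be protected as a bis-MOM ether and its 6-methyl group brominated through the lateral lithio species to the benzylic bromide A1.
Ring B would be saponified, re-esterified as a benzyl ester, formylated to A2 and hydrogenolysed; its carboxylate would be alkylated with A1 to A3 and the MOM groups removed with acid.
Weakest would be the exchange of the ring B ester (hydrolysis of a hindered salicylate, benzylation, hydrogenolysis beside an aldehyde): three operations that add no complexity.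
Next would be the electrophilic formylation of the finished orsellinate ring to A2: the choice between C3 and C5 would rest on chelation alone, and a regioisomer would have to be separated.
Least welcome on late material would be the final MOM cleavage of A3 with strong acid in methanol: the benzylic ester beside the methyl ester could be methanolysed and close to the phthalide, and the aldehyde could form its acetal.

The retrosynthesis cuts ring A itself at C1–C2 and C5–C6 (C1 CO2Me, C2 OH, C3 CH3, C4 OH, C5 H, C6 CH2O–acyl), not the ester C–O bond.
The feature used: C1 and C6, the neighbours that carry the methyl ester and the acyloxymethyl group, are the two sp carbons of a 4-acyloxybut-2-ynoate; C2–C5, with oxygen on C2 and C4 and methyl on C3, are the carbon chain of methyl 2-methylacetoacetate as its bis-silyl dienol ether.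
Ring B arises first, as a cyclohexane-1,3-dione whose only carbon between two ketones (C3) takes the formyl group before aromatization; its acid is esterified once, with methyl 4-hydroxybut-2-ynoate.
Ring A arises last, by Diels–Alder benzannulation onto that alkynyl ester, which should give the target directly.
So no ester is exchanged (one tert-butyl ester is carried and cleaved by acid), no aromatic ring is formylated, and the last step needs no acid-labile protecting group.
No benzylic halide or alcohol beside the ester ever exists, so phthalide closure cannot occur.

Key step: step 8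

Assumption: diene 13 is used as obtained, as a mixture of geometric isomers about its ketene acetal double bond; this is of no consequence because that carbon becomes aromatic. All chiral intermediates (3 to 6 and 15) are racemic and the target is achiral.

Step 1
Reactants: 1 tert-butyl 3-oxobutanoate (tert-butyl acetoacetate); 2 methyl (E)-but-2-enoate (methyl crotonate)
Product: 4 tert-butyl 6-methyl-2,4-dioxocyclohexane-1-carboxylate, via Michael adduct 3 (not isolated)
Conditions: KOtBu (1.1 equiv), tBuOH, reflux, 6 h; then 1 M aq HCl, 0 °C
Reagents that add atoms: none
Why: Michael addition of the acetoacetate enolate to the crotonate followed by Dieckmann (Claisen) closure of the acetyl methyl onto the methyl ester should give the six-membered 1,3-dione, driven by the stable dione enolate; the tert-butyl ester cannot take part in the closure, and the two uncontrolled stereocentres vanish on aromatization in step 3.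

Step 2
Reactants: 4 tert-butyl 6-methyl-2,4-dioxocyclohexane-1-carboxylate
Product: 6 tert-butyl 3-(hydroxymethylidene)-6-methyl-2,4-dioxocyclohexane-1-carboxylate (enol form of the 3-formyl dione), via enaminone 5 (not isolated)
Conditions: Me2NCH(OMe)2 (1.1 equiv), CH2Cl2, rt, 2 h; then 1 M aq HCl, THF, 0 °C → rt
Reagents that add atoms: N,N-dimethylformamide dimethyl acetal, COC(OC)N(C)C; water, O
Why: Condensation of the amide acetal with the only methylene that lies between two ketone carbonyls (C3; C1 carries a single hydrogen and C5 is far less acidic), followed by hydrolysis of the vinylogous amide, should fix the formyl carbon at C3 before any aromatic ring exists, so no regiochemical choice arises.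

Step 3
Reactants: 6 tert-butyl 3-(hydroxymethylidene)-6-methyl-2,4-dioxocyclohexane-1-carboxylate
Product: 7 tert-butyl 3-formyl-2,4-dihydroxy-6-methylbenzoate
Conditions: DDQ (1.1 equiv), 1,4-dioxane, 90 °C, 3 h
Reagents that add atoms: none
Why: Quinone dehydrogenation of the 2-acylcyclohexane-1,3-dione (hydride abstraction from the tertiary C6–H allylic to the C1=C2 enol, then loss of a C5 proton) should give the C5=C6 olefin, which enolizes to the 2-formylresorcinol ring B; the aldehyde, the tert-butyl ester and the 6-methyl group (meta to both hydroxyls) should not be oxidized.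

Step 4
Reactants: 7 tert-butyl 3-formyl-2,4-dihydroxy-6-methylbenzoate
Product: 8 3-formyl-2,4-dihydroxy-6-methylbenzoic acid (haematommic acid)
Conditions: TFA/CH2Cl2 1:4, 0 °C → rt, 2 h; evaporate cold
Reagents that add atoms: none
Why: Acidolysis of the tert-butyl ester (loss of the tert-butyl cation as isobutene) frees the acid without hydroxide, so the hindered, chelated formyl salicylate is never saponified, and the electron-poor ring should resist decarboxylation at room temperature.

Step 5
Reactants: 8 3-formyl-2,4-dihydroxy-6-methylbenzoic acid; 9 methyl 4-hydroxybut-2-ynoate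
Product: 10 4-methoxy-4-oxobut-2-yn-1-yl 3-formyl-2,4-dihydroxy-6-methylbenzoate
Conditions: PPh3 (1.1 equiv) and DIAD (1.1 equiv) premixed, THF, 0 °C; then 9 and 8, 0 °C → rt, 3 h
Reagents that add atoms: none
Why: Mitsunobu esterification: the betaine deprotonates only the carboxylic acid and the carboxylate displaces the primary propargylic alkoxyphosphonium by SN2; because the alcohol and not the acid is activated, the chelated phenols cannot be acylated, and premixing the phosphine with DIAD leaves no free phosphine to add to the ynoate.

Step 6
Reactants: 11 methyl 2-methyl-3-oxobutanoate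
Product: 12 methyl 2-methyl-3-(trimethylsilyloxy)but-2-enoate (mixture of geometric isomers)
Conditions: TMSCl (1.5 equiv), Et3N (1.6 equiv), toluene, rt, 48 h; filter under argon, distil
Reagents that add atoms: chlorotrimethylsilane, C[Si](C)(C)Cl
Why: O-silylation of the enolized β-keto ester is the standard first stage of a Chan diene synthesis.

Step 7
Reactants: 12 methyl 2-methyl-3-(trimethylsilyloxy)but-2-enoate
Product: 13 1-methoxy-2-methyl-1,3-bis(trimethylsilyloxy)buta-1,3-diene
Conditions: LDA (1.1 equiv), THF, −78 °C, 1 h; TMSCl (1.2 equiv), −78 °C → rt; pentane, filter, Kugelrohr distillation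
Reagents that add atoms: chlorotrimethylsilane, C[Si](C)(C)Cl
Why: γ-Deprotonation of the vinylogous ester at the C4 methyl group and O-silylation of the dienolate at the ester oxygen should give the 1,3-bis(silyloxy)diene (Chan–Molander diene synthesis).

Step 8
Reactants: 10 4-methoxy-4-oxobut-2-yn-1-yl 3-formyl-2,4-dihydroxy-6-methylbenzoate; 13 1-methoxy-2-methyl-1,3-bis(trimethylsilyloxy)buta-1,3-diene
Product: 16 methyl 6-[(3-formyl-2,4-dihydroxy-6-methylbenzoyl)oxymethyl]-2,4-dihydroxy-3-methylbenzoate (target), via bis(trimethylsilyl) ether 14 (not isolated), via cyclohexadiene cycloadduct 15 (not isolated)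
Conditions: BSA (2.2 equiv), toluene, 50 °C, 1 h; then 13 (3 equiv), 105 °C, sealed, argon, 24 h; then 0.5 M aq HCl, THF, 0 °C, 20 min
Reagents that add atoms: none
Why: The electron-rich 1,1,3-trioxygenated diene 13 and the ynoate of 14 should combine in a normal-demand [4+2] cycloaddition (a stepwise Michael–Claisen path would give the same constitution) to cyclohexa-1,4-diene 15, whose mixed methyl trimethylsilyl ketal loses methanol to aromatize, and dilute acid then frees the four phenols. The closest known reaction type is the Diels–Alder benzannulation of Danishefsky–Brassard and Chan dienes with acetylenic esters to resorcylates. Ring A is closed by intermolecular [4+2] cycloaddition that forms C1–C2 and C5–C6 of the six-membered carbocycle; no stereocentre is created in the product, and the racemic ketal centre of 15 disappears on aromatization. The regiochemistry is secured by the diene: its CH2 terminus, which carries the largest HOMO coefficient, bonds to the β-carbon of the ynoate, so the hydroxyls end ortho and para to the methyl ester with the methyl between them and the acyloxymethyl group beside the ester. The chemoselectivity needed, alkyne against aldehyde, rests on the absence of any Lewis acid and on the two ortho silyloxy groups that shield and deactivate the formyl group, while silylation with BSA keeps the acidic phenols from protonating the ketene acetal. Because the methyl ester and the acyloxymethyl group arrive together on the alkyne, no benzylic halide or alcohol next to an ester is formed and phthalide closure is excluded.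

**Compound list**
1 | tert-butyl 3-oxobutanoate | CC(=O)CC(=O)OC(C)(C)C | starting material
2 | methyl (E)-but-2-enoate | C/C=C/C(=O)OC | starting material
3 | Michael adduct: 1-tert-butyl 5-methyl 2-acetyl-3-methylpentanedioate (not isolated; racemic diastereomers) | CC(=O)C(C(=O)OC(C)(C)C)C(C)CC(=O)OC | intermediate
4 | tert-butyl 6-methyl-2,4-dioxocyclohexane-1-carboxylate (racemic diastereomer and enol mixture) | CC1CC(=O)CC(=O)C1C(=O)OC(C)(C)C | intermediate
5 | enaminone: tert-butyl 3-[(dimethylamino)methylidene]-6-methyl-2,4-dioxocyclohexane-1-carboxylate (not isolated; racemic) | CN(C)C=C1C(=O)CC(C)C(C(=O)OC(C)(C)C)C1=O | intermediate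
6 | tert-butyl 3-(hydroxymethylidene)-6-methyl-2,4-dioxocyclohexane-1-carboxylate (racemic; tautomer of the 3-formyl dione) | OC=C1C(=O)CC(C)C(C(=O)OC(C)(C)C)C1=O | intermediate
7 | tert-butyl 3-formyl-2,4-dihydroxy-6-methylbenzoate | Cc1cc(O)c(C=O)c(O)c1C(=O)OC(C)(C)C | intermediate
8 | 3-formyl-2,4-dihydroxy-6-methylbenzoic acid | Cc1cc(O)c(C=O)c(O)c1C(=O)O | intermediate
9 | methyl 4-hydroxybut-2-ynoate | COC(=O)C#CCO | starting material
10 | 4-methoxy-4-oxobut-2-yn-1-yl 3-formyl-2,4-dihydroxy-6-methylbenzoate | COC(=O)C#CCOC(=O)c1c(C)cc(O)c(C=O)c1O | intermediate
11 | methyl 2-methyl-3-oxobutanoate | CC(=O)C(C)C(=O)OC | starting material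
12 | methyl 2-methyl-3-(trimethylsilyloxy)but-2-enoate (mixture of geometric isomers) | COC(=O)C(C)=C(C)O[Si](C)(C)C | intermediate
13 | 1-methoxy-2-methyl-1,3-bis(trimethylsilyloxy)buta-1,3-diene (mixture of geometric isomers) | C=C(O[Si](C)(C)C)C(C)=C(OC)O[Si](C)(C)C | intermediate
14 | 4-methoxy-4-oxobut-2-yn-1-yl 3-formyl-6-methyl-2,4-bis(trimethylsilyloxy)benzoate (not isolated) | COC(=O)C#CCOC(=O)c1c(C)cc(O[Si](C)(C)C)c(C=O)c1O[Si](C)(C)C | intermediate
15 | cycloadduct: methyl 2-{[3-formyl-6-methyl-2,4-bis(trimethylsilyloxy)benzoyl]oxymethyl}-6-methoxy-5-methyl-4,6-bis(trimethylsilyloxy)cyclohexa-1,4-diene-1-carboxylate (not isolated; racemic) | COC(=O)C1=C(COC(=O)c2c(C)cc(O[Si](C)(C)C)c(C=O)c2O[Si](C)(C)C)CC(O[Si](C)(C)C)=C(C)C1(OC)O[Si](C)(C)C | intermediate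
16 | methyl 6-[(3-formyl-2,4-dihydroxy-6-methylbenzoyl)oxymethyl]-2,4-dihydroxy-3-methylbenzoate (achiral) | COC(=O)c1c(COC(=O)c2c(C)cc(O)c(C=O)c2O)cc(O)c(C)c1O | target

Total step count: 8. Longest linear sequence: 6 steps (steps 1 to 5, then step 8; the diene is made in steps 6 and 7).

Steps most likely to fail:

Step 8. The diene could add to the aryl aldehyde of 14 (hetero-Diels–Alder or Mukaiyama-type addition), or the cycloaddition to the disubstituted alkyne could be too slow and the diene could decompose first. Ring A would then be built on a dienophile that lacks ring B. Diene 13 would be heated with commercial methyl 4-chlorobut-2-ynoate F1 (toluene, 90 °C; dilute aqueous HCl work-up) to give methyl 6-(chloromethyl)-2,4-dihydroxy-3-methylbenzoate F2. The carboxylate of acid 8 (KHCO3, 1.1 equiv, DMF, rt), in which only the acid is ionized, would then displace the benzylic chloride. This fallback sets out from 13 and 8 and returns to the route at 16.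

Step 3. Hydride abstraction from the electron-poor triketone 6 could be too slow, or the formyl group could be lost under oxidation. The double bond would then be introduced by selenoxide elimination. Selenenylation at C1, the enolizable carbon between ketone and ester (PhSeCl, pyridine, CH2Cl2, 0 °C), should give tert-butyl 3-(hydroxymethylidene)-6-methyl-2,4-dioxo-1-(phenylselanyl)cyclohexane-1-carboxylate F3. Oxidation (30% H2O2, CH2Cl2, 0 °C) should bring about syn elimination toward C6–H; the resulting C1=C6 olefin is a keto tautomer of the arene and should enolize. This fallback sets out from 6 and returns at 7.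

Step 5. The chelated 4-hydroxyl could be alkylated in competition with the carboxylate, or phosphine could add to the ynoate. The ester would then be made by carboxylate alkylation instead of alcohol activation. Alcohol 9 would be converted into methyl 4-bromobut-2-ynoate F4 (CBr4, PPh3, CH2Cl2, 0 °C), and the potassium carboxylate of 8 (KHCO3, 1.1 equiv, DMF, rt) would displace the propargylic bromide. This fallback sets out from 8 and 9 and returns at 10.

Further compounds
F1 | step 8 | methyl 4-chlorobut-2-ynoate | COC(=O)C#CCCl
F2 | step 8 | methyl 6-(chloromethyl)-2,4-dihydroxy-3-methylbenzoate | COC(=O)c1c(CCl)cc(O)c(C)c1O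
F3 | step 3 | tert-butyl 3-(hydroxymethylidene)-6-methyl-2,4-dioxo-1-(phenylselanyl)cyclohexane-1-carboxylate (racemic) | CC1CC(=O)C(=CO)C(=O)C1([Se]c2ccccc2)C(=O)OC(C)(C)C
F4 | step 5 | methyl 4-bromobut-2-ynoate | COC(=O)C#CCBr
A1 | direct plan | methyl 6-(bromomethyl)-2,4-bis(methoxymethoxy)-3-methylbenzoate | COCOc1cc(CBr)c(C(=O)OC)c(OCOC)c1C
A2 | direct plan | benzyl 3-formyl-2,4-dihydroxy-6-methylbenzoate | Cc1cc(O)c(C=O)c(O)c1C(=O)OCc1ccccc1
A3 | direct plan | [2-(methoxycarbonyl)-3,5-bis(methoxymethoxy)-4-methylphenyl]methyl 3-formyl-2,4-dihydroxy-6-methylbenzoate | COCOc1cc(COC(=O)c2c(C)cc(O)c(C=O)c2O)c(C(=O)OC)c(OCOC)c1C
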